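The runs stem from a simulated flask on assumed constants, noise included.

**Next charge.** Leave the solid reagent at 1.20 mM and follow the noon flask on to 80 min; that was the call I had to make, and I made it from the noon run.

- noon: starting material 0.0010 M; solid reagent 1.2 mM; free catalyst 2 µM; second catalyst 1 µM; the very flask that is asked about, followed so far
- flask: starting material 0.0010 M; solid reagent 1.20 mM; free catalyst 2.0 µM; second catalyst 1.0 µM; time 80 min

- noon (time / min: uncatalysed product / %, target / %): 1.00: 0.7, 0; 3.00: 1.3, 4.9; 6.00: 1.8, 15.8; 8.00: 1.6, 23.7; 12.0: 2.0, 38.6; 15.0: 1.6, 47.1

(each reading ± 0.3 percentage points)

- solid reagent is a solid; its amount is given per volume of the solution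
- what was read earlier has a scatter of 0.3 percentage points, one standard deviation
- reactions considered so far: coupling partner + second catalyst + intermediate -> second catalyst + target; solid reagent <-> coupling partner; starting material + coupling partner -> uncatalysed product; starting material + free catalyst -> free catalyst + intermediate
- at the start none of the solid reagent is in solution

- ratio of uncatalysed product to target at 1.0 min
- ratio of uncatalysed product to target at 10 min
- ratio of uncatalysed product to target at 80 min
- which of uncatalysed product and target there is more of at 80 min

**The cover.** By the reactions considered, the target and the uncatalysed product each take one coupling partner, and the coupling partner comes from the solid reagent. So I divided the solid reagent charged by the starting material charged and got 1.20, the cover. In this flask the solid reagent charged was more than the starting material charged, which made the starting material the limiting reagent, so I left the charge as it was.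

**My reckoning.** In the noon run the uncatalysed product read 1.8 %, 1.6 %, 2.0 % and 1.6 % from 6.00 min to 15.0 min, which I took as level at a mean of 1.75 %. With the charge fully converted to the two products, the ratio is 0.0178, and I committed to that as the low end for 80 min. The reading of target at 1.00 min, 0 % with a scatter of 0.3 percentage points, gave me no usable ratio.

**The forecast.** The forecast gave 2, 0.058 and 0.021, with target ahead, a last ratio above mine, holding that “the 1.2 equivalents of solid should carry the target to about 95 %”.

**The flask.** The flask gave 1.63, 0.0623 and 0.0204, with target ahead at 95.8 % against 1.95 %, and 2.29 % still stood as intermediate at 80.0 min.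

    coupling partner + second catalyst + intermediate → second catalyst + target (k = 2.60 × 10⁶ L² mol⁻² s⁻¹)
    solid reagent ⇌ coupling partner, rate k2*(cs2 - [coupling partner]) while solid is left; crystals form when [coupling partner] > cs2 (solubility = 0.520 mM, k = 0.00430 s⁻¹)
    starting material + coupling partner → uncatalysed product (k = 3.90 L mol⁻¹ s⁻¹)
    starting material + free catalyst → free catalyst + intermediate (k = 8700 L mol⁻¹ s⁻¹)

**The cover again.** In this flask the cover of 1.20 left a spare 0.200 mM, and [coupling partner] stood at 2.00 × 10⁻⁴ M after 800 min. The neighbour charged with 0.0040 M of starting material had a cover of 0.300, that is, solid reagent for 30.0 % of its charge. That neighbour ended with 28.5 % target, 1.45 % uncatalysed product and 70.0 % intermediate.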